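**Plan**

- Retrosynthesis: the interflavan bond C4(upper)–C8(lower) is cut first, giving a C4-activated tri-O-benzyl-(−)-epiafzelechin and penta-O-benzyl-(−)-epigallocatechin. Ring C of the upper unit is then cut at O1–C8a and at C3–C4.
- Enabling feature: C3 is an oxygenated carbon between the O1-bearing C2 and the benzylic C4, and ring A carries oxygen at C5, C7 and C8a. So C2–C3 becomes a mandelic acid held as a 1,3-dioxolan-4-one (O1 masked in a temporary ring), C4 the α-carbon of an arylacetate (ester as activating group), and ring A a 2,4,6-trifluorophenyl ring whose fluorines activate one another for SNAr and are later exchanged for oxygen.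
- Forward: rings A and B are bought. Ring C is closed in one operation by enolate acylation (C3–C4) followed by alkoxide SNAr (O1–C8a). Decarboxylation, ketone reduction, fluorine-to-benzyloxy exchange and C4 oxidation give the electrophile, which is joined to the lower unit and debenzylated.
- Stereochemistry: C2 and C3 (2R,3R, cis) come from a dynamic kinetic resolution in the asymmetric transfer hydrogenation of the configurationally labile flavan-3-one. C4 (4R, trans to 3-OH) comes from substrate-controlled attack on the C4 cation. The two centres of the lower unit come from natural (−)-epigallocatechin.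

Key step: step 4

Assumption: in step 6 one antipode of the catalyst is taken to reduce the (2R) ketone selectively and give the (2R,3R) alcohol; whichever does so is used.

Step 1
Reactants: 1 4-(benzyloxy)benzaldehyde
Product: 2 racemic 2-[4-(benzyloxy)phenyl]-2-hydroxyacetic acid
Conditions: CHBr3, KOH, LiCl, 1,4-dioxane/H2O, 0 °C to rt; then aq. HCl
Reagents that add atoms: bromoform BrC(Br)Br; potassium hydroxide [K+].[OH-]
Why: Tribromomethanide adds to the aldehyde, the carbinol closes to a gem-dibromo epoxide and hydroxide opens and hydrolyses it to the α-hydroxy acid (Jocic-type haloform homologation, known for electron-rich benzaldehydes); the new centre (C2 of the target) is left racemic on purpose because it is equilibrated and fixed in step 6.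

Step 2
Reactants: 2 racemic 2-[4-(benzyloxy)phenyl]-2-hydroxyacetic acid
Product: 3 racemic 5-[4-(benzyloxy)phenyl]-2,2-dimethyl-1,3-dioxolan-4-one
Conditions: Me2C(OMe)2, TsOH·H2O (cat.), acetone, rt
Reagents that add atoms: 2,2-dimethoxypropane COC(C)(C)OC
Why: Acid-catalysed acetalisation of the α-hydroxy acid (1,3-dioxolan-4-one formation) turns the carboxyl group into a lactone-type acyl donor and locks O1 in a ring that falls apart only after acyl transfer.

Step 3
Reactants: 4 2-(2,4,6-trifluorophenyl)acetic acid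
Product: 5 tert-butyl 2-(2,4,6-trifluorophenyl)acetate
Conditions: isobutylene, H2SO4 (cat.), CH2Cl2, rt, sealed tube
Reagents that add atoms: 2-methylpropene CC(C)=C
Why: Acid-catalysed addition of the carboxylic acid to isobutylene gives the tert-butyl ester, which makes C4 enolisable, resists self-condensation and lactonisation, and can later leave as isobutylene and CO2.

Step 4
Reactants: 5 tert-butyl 2-(2,4,6-trifluorophenyl)acetate; 3 racemic 5-[4-(benzyloxy)phenyl]-2,2-dimethyl-1,3-dioxolan-4-one
Product: 7 racemic tert-butyl 2-[4-(benzyloxy)phenyl]-5,7-difluoro-3-hydroxy-2H-chromene-4-carboxylate, via acyclic hydroxy keto ester 6 (not isolated)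
Conditions: 5, KN(SiMe3)2, THF, −78 °C; 3, −78 to 0 °C; KOtBu, DMF, 60 °C; aq. HCl
Reagents that add atoms: none
Why: Proposed new method: the potassium enolate of 5 (C4) attacks the lactone carbonyl of 3 (C3) and the tetrahedral intermediate collapses with loss of acetone, so that formation of the C3–C4 bond itself unmasks the C2 alkoxide (O1); after the second equivalent of base this alkoxide displaces the ortho fluorine at C8a through a Meisenheimer intermediate stabilised by the two remaining meta fluorines. The closest known reaction types are the Claisen acylation of ester enolates by 1,3-dioxolan-4-ones (as used for tetronic acids) and the alkoxide SNAr pyran closure on 2,4,6-trifluorophenyl units, which have not been run as one annulation. Ring C is closed as a six-membered ring by intramolecular addition–elimination at the sp2 carbon C8a (6-exo-trig with respect to the C8a=C8 bond). No stereocentre is set under control: C3 and C4 emerge sp2 (enol of the β-keto ester) and C2 is left racemic on purpose, since it is epimerisable next to the C3 carbonyl and is fixed in step 6. The step needs C-acylation before any aryl ether formation, and six-membered O-arylation in preference to five-membered closures (lactonisation onto the ester, or O-arylation by the enolate oxygen); the first is secured because O1 stays locked in the dioxolanone until the C–C bond exists, which also rules out attack at the para fluorine, and the second by the bulky, enolate-deactivated tert-butyl ester and the far higher nucleophilicity of the alkoxide, which the chelated Z-enolate holds next to the aryl ring.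

Step 5
Reactants: 7 racemic tert-butyl 2-[4-(benzyloxy)phenyl]-5,7-difluoro-3-hydroxy-2H-chromene-4-carboxylate
Product: 9 racemic 2-[4-(benzyloxy)phenyl]-5,7-difluoro-2H-chromen-3(4H)-one, via keto acid 8 (not isolated)
Conditions: TsOH·H2O (cat.), toluene, 80 °C
Reagents that add atoms: none
Why: Acid-catalysed loss of isobutylene from the tert-butyl β-keto ester and decarboxylation of the resulting β-keto acid remove the activating group from C4 and leave the flavan-3-one, whose C2 stays racemic and labile.

Step 6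
Reactants: 9 racemic 2-[4-(benzyloxy)phenyl]-5,7-difluoro-2H-chromen-3(4H)-one
Product: 10 (2R,3R)-2-[4-(benzyloxy)phenyl]-5,7-difluorochroman-3-ol (2,3-cis)
Conditions: RuCl(p-cymene)(TsDPEN) (cat., the antipode that furnishes the (2R,3R) alcohol), HCO2H/Et3N, EtOAc, 40 °C
Reagents that add atoms: none
Why: Noyori–Ikariya asymmetric transfer hydrogenation under dynamic kinetic resolution: C2 (α to the ketone, benzylic and α-oxygenated) epimerises through the enol faster than hydride transfer, the catalyst reduces one ketone enantiomer, and hydride enters C3 anti to the C2 aryl group, which should give the 2,3-cis (2R,3R) alcohol.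

Step 7
Reactants: 10 (2R,3R)-2-[4-(benzyloxy)phenyl]-5,7-difluorochroman-3-ol
Product: 11 (2R,3R)-5,7-bis(benzyloxy)-2-[4-(benzyloxy)phenyl]chroman-3-ol (5,7,4'-tri-O-benzyl-(−)-epiafzelechin)
Conditions: BnOH, NaH, NMP, 0 °C then 120 °C
Reagents that add atoms: benzyl alcohol OCc1ccccc1
Why: Twofold SNAr of benzyloxide on the fluoroarene (each C–F carbon lies meta to two electronegative substituents that stabilise the Meisenheimer anion inductively), a known way to turn a fluorinated ring A into the phloroglucinol diether; C2 and C3 carry no acidic hydrogen and should keep their configuration.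

Step 8
Reactants: 11 (2R,3R)-5,7-bis(benzyloxy)-2-[4-(benzyloxy)phenyl]chroman-3-ol
Product: 12 (2R,3R,4S)-5,7-bis(benzyloxy)-2-[4-(benzyloxy)phenyl]-4-(2-ethoxyethoxy)chroman-3-ol (2,3-cis, 3,4-trans)
Conditions: DDQ, 2-ethoxyethanol, CH2Cl2, rt
Reagents that add atoms: 2-ethoxyethanol CCOCCO
Why: DDQ abstracts hydride from the benzylic C4 (cation stabilised by the ortho and para benzyloxy groups of ring A) and the alcohol adds trans to the C3 hydroxyl, a well-precedented C4 activation of benzylated flavan-3-ols; the C4 configuration is of no consequence because C4 is ionised again in step 10.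

Step 9
Reactants: 13 (−)-epigallocatechin
Product: 14 (2R,3R)-5,7-bis(benzyloxy)-2-[3,4,5-tris(benzyloxy)phenyl]chroman-3-ol (penta-O-benzyl-(−)-epigallocatechin)
Conditions: BnBr, K2CO3, DMF, 0 °C to rt, argon
Reagents that add atoms: benzyl bromide BrCc1ccccc1
Why: Williamson etherification of the five phenols, which K2CO3 deprotonates while the secondary C3 hydroxyl stays untouched; the C2 and C3 centres of the chiral pool are kept.

Step 10
Reactants: 12 (2R,3R,4S)-5,7-bis(benzyloxy)-2-[4-(benzyloxy)phenyl]-4-(2-ethoxyethoxy)chroman-3-ol; 14 (2R,3R)-5,7-bis(benzyloxy)-2-[3,4,5-tris(benzyloxy)phenyl]chroman-3-ol (3 equiv)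
Product: 15 (2R,3R,4R)-5,7-bis(benzyloxy)-2-[4-(benzyloxy)phenyl]-4-[(2R,3R)-5,7-bis(benzyloxy)-3-hydroxy-2-[3,4,5-tris(benzyloxy)phenyl]chroman-8-yl]chroman-3-ol (octa-O-benzyl dimer)
Conditions: Me3SiOTf (cat.), CH2Cl2, −78 °C
Reagents that add atoms: none
Why: The Lewis acid ionises the C4 ether to the benzylic cation stabilised by ring A, which alkylates the electron-rich C8 of 14 (Friedel–Crafts type flavan coupling, well precedented for benzylated 2,3-cis units); attack anti to the axial C3 hydroxyl and the C2 aryl group should give the 3,4-trans (4R, 4β) bond, and the excess of 14 suppresses self-condensation of 12.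

Step 11
Reactants: 15 octa-O-benzyl dimer
Product: 16 epiafzelechin-(4β→8)-epigallocatechin, (2R,3R,4R)-2-(4-hydroxyphenyl)-4-[(2R,3R)-3,5,7-trihydroxy-2-(3,4,5-trihydroxyphenyl)chroman-8-yl]chromane-3,5,7-triol
Conditions: H2 (1 atm), Pd(OH)2/C, THF/MeOH/H2O, rt
Reagents that add atoms: none
Why: Hydrogenolysis of the eight benzyl ethers under neutral conditions, which should leave the acid-labile interflavan bond and all five stereocentres untouched.

**Compound list**

1 | 4-(benzyloxy)benzaldehyde | O=Cc1ccc(OCc2ccccc2)cc1 | starting material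
2 | racemic 2-[4-(benzyloxy)phenyl]-2-hydroxyacetic acid | OC(C(=O)O)c1ccc(OCc2ccccc2)cc1 | intermediate
3 | racemic 5-[4-(benzyloxy)phenyl]-2,2-dimethyl-1,3-dioxolan-4-one | CC1(C)OC(c2ccc(OCc3ccccc3)cc2)C(=O)O1 | intermediate
4 | 2-(2,4,6-trifluorophenyl)acetic acid | OC(=O)Cc1c(F)cc(F)cc1F | starting material
5 | tert-butyl 2-(2,4,6-trifluorophenyl)acetate | CC(C)(C)OC(=O)Cc1c(F)cc(F)cc1F | intermediate
6 | tert-butyl 4-[4-(benzyloxy)phenyl]-4-hydroxy-3-oxo-2-(2,4,6-trifluorophenyl)butanoate (present as its potassium enolate, stereoisomer mixture, not isolated) | CC(C)(C)OC(=O)C(c1c(F)cc(F)cc1F)C(=O)C(O)c1ccc(OCc2ccccc2)cc1 | intermediate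
7 | racemic tert-butyl 2-[4-(benzyloxy)phenyl]-5,7-difluoro-3-hydroxy-2H-chromene-4-carboxylate | CC(C)(C)OC(=O)C1=C(O)C(c2ccc(OCc3ccccc3)cc2)Oc2cc(F)cc(F)c21 | intermediate
8 | racemic 2-[4-(benzyloxy)phenyl]-5,7-difluoro-3-hydroxy-2H-chromene-4-carboxylic acid (not isolated) | OC(=O)C1=C(O)C(c2ccc(OCc3ccccc3)cc2)Oc2cc(F)cc(F)c21 | intermediate
9 | racemic 2-[4-(benzyloxy)phenyl]-5,7-difluoro-2H-chromen-3(4H)-one | O=C1Cc2c(F)cc(F)cc2OC1c1ccc(OCc2ccccc2)cc1 | intermediate
10 | (2R,3R)-2-[4-(benzyloxy)phenyl]-5,7-difluorochroman-3-ol | Fc1cc(F)c2c(c1)O[C@H](c1ccc(OCc3ccccc3)cc1)[C@H](O)C2 | intermediate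
11 | (2R,3R)-5,7-bis(benzyloxy)-2-[4-(benzyloxy)phenyl]chroman-3-ol | O(Cc1ccccc1)c1cc(OCc2ccccc2)c2c(c1)O[C@H](c1ccc(OCc3ccccc3)cc1)[C@H](O)C2 | intermediate
12 | (2R,3R,4S)-5,7-bis(benzyloxy)-2-[4-(benzyloxy)phenyl]-4-(2-ethoxyethoxy)chroman-3-ol | c1ccc(COc2ccc([C@H]3Oc4cc(OCc5ccccc5)cc(OCc5ccccc5)c4[C@H](OCCOCC)[C@H]3O)cc2)cc1 | intermediate
13 | (−)-epigallocatechin, (2R,3R)-2-(3,4,5-trihydroxyphenyl)chromane-3,5,7-triol | Oc1cc(O)c2c(c1)O[C@H](c1cc(O)c(O)c(O)c1)[C@H](O)C2 | starting material
14 | (2R,3R)-5,7-bis(benzyloxy)-2-[3,4,5-tris(benzyloxy)phenyl]chroman-3-ol | O(Cc1ccccc1)c1cc(OCc2ccccc2)c2c(c1)O[C@H](c1cc(OCc3ccccc3)c(OCc3ccccc3)c(OCc3ccccc3)c1)[C@H](O)C2 | intermediate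
15 | (2R,3R,4R)-5,7-bis(benzyloxy)-2-[4-(benzyloxy)phenyl]-4-[(2R,3R)-5,7-bis(benzyloxy)-3-hydroxy-2-[3,4,5-tris(benzyloxy)phenyl]chroman-8-yl]chroman-3-ol | C(c5ccccc5)Oc1ccc([C@H]2Oc3cc(OCc5ccccc5)cc(OCc5ccccc5)c3[C@H](c3c(OCc5ccccc5)cc(OCc5ccccc5)c4c3O[C@H](c3cc(OCc5ccccc5)c(OCc5ccccc5)c(OCc5ccccc5)c3)[C@H](O)C4)[C@H]2O)cc1 | intermediate
16 | epiafzelechin-(4β→8)-epigallocatechin, (2R,3R,4R)-2-(4-hydroxyphenyl)-4-[(2R,3R)-3,5,7-trihydroxy-2-(3,4,5-trihydroxyphenyl)chroman-8-yl]chromane-3,5,7-triol | Oc1ccc([C@H]2Oc3cc(O)cc(O)c3[C@H](c3c(O)cc(O)c4c3O[C@H](c3cc(O)c(O)c(O)c3)[C@H](O)C4)[C@H]2O)cc1 | target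

**Step count and risks**

Total step count: 11. Longest linear sequence: 9 steps (steps 1, 2, 4, 5, 6, 7, 8, 10, 11).

Steps most likely to fail:

1. Step 4 (the labelled step). Proton transfer from C5–H of 3 to the ester enolate may outrun acylation. After acylation, the liberated alkoxide may lactonise onto the ester, or the enolate oxygen may O-arylate, in place of the six-membered SNAr closure. The fallback uses known chemistry, sets out from 3 and comes back to the route at 9 (steps 3 to 5 are then not needed). Compound 3 is opened with MeNH(OMe)·HCl and i-PrMgCl (THF, −20 °C) to 2-[4-(benzyloxy)phenyl]-2-hydroxy-N-methoxy-N-methylacetamide F1, which is silylated (t-BuMe2SiCl, imidazole, DMF) to 2-[4-(benzyloxy)phenyl]-2-[(tert-butyldimethylsilyl)oxy]-N-methoxy-N-methylacetamide F2. A Weinreb ketone synthesis with 2,4,6-trifluorobenzylmagnesium bromide (from the commercial benzyl bromide and Mg in Et2O; THF, −78 to 0 °C) should give 1-[4-(benzyloxy)phenyl]-1-[(tert-butyldimethylsilyl)oxy]-3-(2,4,6-trifluorophenyl)propan-2-one F3. Desilylation with Bu4NF (THF, 0 °C) followed by K2CO3 in DMF at 50 °C should close ring C by alkoxide SNAr and give 9 directly.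

2. Step 6. Epimerisation at C2 may be too slow relative to hydride transfer, so that the reaction stops as a simple kinetic resolution, or facial selection by the catalyst may be poor. The fallback sets out from 9 and comes back at 10. Reduction with LiBH(s-Bu)3 (THF, −78 °C) should attack anti to the C2 aryl group and give the racemic cis alcohol, that is 10 together with its mirror image (2S,3S)-2-[4-(benzyloxy)phenyl]-5,7-difluorochroman-3-ol F4. The two are separated by preparative chromatography on a chiral stationary phase, and F4 is returned to 9 by Dess–Martin oxidation so that the material is recycled.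

3. Step 7. The second displacement may stall because the ring has become electron-rich and carries a nearby alkoxide, and the C3 alkoxide may etherify another molecule under the forcing conditions. The fallback moves the oxygenation to the start; it sets out from 4 and comes back at 11.
   - Compound 4, as its sodium carboxylate (not conjugated with the ring), is heated with BnOH and NaH in NMP at 90 °C. The para fluorine and then one of the two equivalent ortho fluorines should be displaced, giving 2-[2,4-bis(benzyloxy)-6-fluorophenyl]acetic acid F5.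
   - Isobutylene and catalytic H2SO4 give tert-butyl 2-[2,4-bis(benzyloxy)-6-fluorophenyl]acetate F6.
   - The protocol of step 4 with 3 (second stage in DMSO at 90 to 100 °C, since a single fluorine remains) should lead through tert-butyl 4-[4-(benzyloxy)phenyl]-2-[2,4-bis(benzyloxy)-6-fluorophenyl]-4-hydroxy-3-oxobutanoate F7 (not isolated) to tert-butyl 5,7-bis(benzyloxy)-2-[4-(benzyloxy)phenyl]-3-hydroxy-2H-chromene-4-carboxylate F8.
   - TsOH in toluene at 80 °C gives, through 5,7-bis(benzyloxy)-2-[4-(benzyloxy)phenyl]-3-hydroxy-2H-chromene-4-carboxylic acid F9 (not isolated), the ketone 5,7-bis(benzyloxy)-2-[4-(benzyloxy)phenyl]-2H-chromen-3(4H)-one F10.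
   - The conditions of step 6 applied to F10 should give 11.

Further compounds

F1 | step 4 | 2-[4-(benzyloxy)phenyl]-2-hydroxy-N-methoxy-N-methylacetamide | CON(C)C(=O)C(O)c1ccc(OCc2ccccc2)cc1
F2 | step 4 | 2-[4-(benzyloxy)phenyl]-2-[(tert-butyldimethylsilyl)oxy]-N-methoxy-N-methylacetamide | CON(C)C(=O)C(O[Si](C)(C)C(C)(C)C)c1ccc(OCc2ccccc2)cc1
F3 | step 4 | 1-[4-(benzyloxy)phenyl]-1-[(tert-butyldimethylsilyl)oxy]-3-(2,4,6-trifluorophenyl)propan-2-one | CC(C)(C)[Si](C)(C)OC(C(=O)Cc1c(F)cc(F)cc1F)c1ccc(OCc2ccccc2)cc1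
F4 | step 6 | (2S,3S)-2-[4-(benzyloxy)phenyl]-5,7-difluorochroman-3-ol | Fc1cc(F)c2c(c1)O[C@@H](c1ccc(OCc3ccccc3)cc1)[C@@H](O)C2
F5 | step 7 | 2-[2,4-bis(benzyloxy)-6-fluorophenyl]acetic acid | OC(=O)Cc1c(F)cc(OCc2ccccc2)cc1OCc1ccccc1
F6 | step 7 | tert-butyl 2-[2,4-bis(benzyloxy)-6-fluorophenyl]acetate | CC(C)(C)OC(=O)Cc1c(F)cc(OCc2ccccc2)cc1OCc1ccccc1
F7 | step 7 | tert-butyl 4-[4-(benzyloxy)phenyl]-2-[2,4-bis(benzyloxy)-6-fluorophenyl]-4-hydroxy-3-oxobutanoate | CC(C)(C)OC(=O)C(c1c(F)cc(OCc2ccccc2)cc1OCc1ccccc1)C(=O)C(O)c1ccc(OCc2ccccc2)cc1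
F8 | step 7 | tert-butyl 5,7-bis(benzyloxy)-2-[4-(benzyloxy)phenyl]-3-hydroxy-2H-chromene-4-carboxylate | CC(C)(C)OC(=O)C1=C(O)C(c2ccc(OCc3ccccc3)cc2)Oc2cc(OCc3ccccc3)cc(OCc3ccccc3)c21
F9 | step 7 | 5,7-bis(benzyloxy)-2-[4-(benzyloxy)phenyl]-3-hydroxy-2H-chromene-4-carboxylic acid | OC(=O)C1=C(O)C(c2ccc(OCc3ccccc3)cc2)Oc2cc(OCc3ccccc3)cc(OCc3ccccc3)c21
F10 | step 7 | 5,7-bis(benzyloxy)-2-[4-(benzyloxy)phenyl]-2H-chromen-3(4H)-one | O=C1Cc2c(OCc3ccccc3)cc(OCc3ccccc3)cc2OC1c1ccc(OCc2ccccc2)cc1
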